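**Plan**

1. Numbering (germacranolide): C1 ketone, C2=C3, the ring O and C10 (C14 methyl) form the furanone; C4(C15)=C5; C6–O–C12(=O)–C11(=C13)–C7 is the lactone; C8 carries the ester; C9 links C8 to C10.
2. Retrosynthesis: cut O–C3 (furanone), then C1–C2 (alkynyl–aldehyde closure of the ten-membered carbocycle), the C8 ester and C11=C13, the lactone O–C12, C6–C7 (aldol) and C7–C8 (Stetter).
3. Forward: aldehyde 8 and methyl acrylate give keto ester 10 (C7–C8); aldol with enynal 4 joins the chain (C6–C7); the rings then arise in the order γ-lactone (step 8), ten-membered carbocycle (step 14), furanone (step 16).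
4. Stereochemistry: C10 from (S)-citramalic acid; C6 and C7 from a reagent-controlled syn boron aldol; C8 by hydroxyl-directed 1,3-anti reduction relayed from C6; the 4Z alkene from commercial (Z)-3-methylpent-2-en-4-yn-1-ol; the C2=C3 geometry from the ring closure itself.
5. Enabling feature: the tertiary C10 hydroxyl is α to the C1 carbonyl of the ynone C1(=O)–C2≡C3 held inside the ten-membered ring, so its oxygen and C3 are 1,4-related; attack on the bent alkyne relieves ring strain and lays the one-atom oxygen bridge of the 11-oxabicyclo[6.2.1]undecane across the carbocycle as the last ring.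

Key step: step 16

Step 1
Reactants: 1 (Z)-3-methylpent-2-en-4-yn-1-ol
Product: 3 (Z)-3-methyl-5-(trimethylsilyl)pent-2-en-4-yn-1-ol, via bis-silylated ether 2 (not isolated)
Conditions: n-BuLi (2.1 equiv), THF, −78 °C; TMSCl (2.2 equiv), −78 °C to rt; then 1 M aq HCl, rt
Reagents that add atoms: chlorotrimethylsilane, C[Si](C)(C)Cl
Why: Double deprotonation (O–H and alkynyl C–H), bis-silylation and selective acid hydrolysis of the labile silyl ether is the standard C-silylation of alkynols and leaves the Z alkene untouched.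

Step 2
Reactants: 3 (Z)-3-methyl-5-(trimethylsilyl)pent-2-en-4-yn-1-ol
Product: 4 (Z)-3-methyl-5-(trimethylsilyl)pent-2-en-4-ynal
Conditions: MnO2 (activated, excess), CH2Cl2, rt, dark
Reagents that add atoms: none
Why: Allylic oxidation with MnO2 is neutral and mild, so the (Z)-enal should form without Z/E isomerisation; it is used promptly.

Step 3
Reactants: 5 (S)-citramalic acid [(2S)-2-hydroxy-2-methylbutanedioic acid]
Product: 6 (2S)-2-methylbutane-1,2,4-triol
Conditions: BH3·SMe2, B(OMe)3, THF, 0 °C to rt; then MeOH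
Reagents that add atoms: none
Why: Borane reduces both carboxyl groups of hydroxy diacids (as with malic acid) and does not touch the tertiary carbinol centre, which becomes C10.

Step 4
Reactants: 6 (2S)-2-methylbutane-1,2,4-triol
Product: 7 2-[(4S)-2,2,4-trimethyl-1,3-dioxolan-4-yl]ethan-1-ol
Conditions: 2,2-dimethoxypropane, CSA (cat.), CH2Cl2, rt
Reagents that add atoms: 2,2-dimethoxypropane, COC(C)(C)OC
Why: Acetonide formation under thermodynamic control favours the five-membered dioxolane of the 1,2-diol over the six-membered dioxane, leaving the C8 primary alcohol free.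

Step 5
Reactants: 7 2-[(4S)-2,2,4-trimethyl-1,3-dioxolan-4-yl]ethan-1-ol
Product: 8 2-[(4S)-2,2,4-trimethyl-1,3-dioxolan-4-yl]acetaldehyde
Conditions: TEMPO (10 mol%), PhI(OAc)2, CH2Cl2, rt
Reagents that add atoms: none
Why: Oxoammonium-mediated oxidation of a primary alcohol stops at the aldehyde and is mild enough for the acetonide.

Step 6
Reactants: 8 2-[(4S)-2,2,4-trimethyl-1,3-dioxolan-4-yl]acetaldehyde; 9 methyl acrylate
Product: 10 methyl 4-oxo-5-[(4S)-2,2,4-trimethyl-1,3-dioxolan-4-yl]pentanoate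
Conditions: 3-benzyl-5-(2-hydroxyethyl)-4-methylthiazolium chloride (20 mol%), Et3N, 1,4-dioxane, 70 °C
Reagents that add atoms: none
Why: Stetter reaction: the thiazolylidene turns the aliphatic aldehyde into an acyl anion equivalent that adds 1,4 to the acrylate, forming C7–C8 and the γ-keto ester in one step.

Step 7
Reactants: 10 methyl 4-oxo-5-[(4S)-2,2,4-trimethyl-1,3-dioxolan-4-yl]pentanoate; 4 (Z)-3-methyl-5-(trimethylsilyl)pent-2-en-4-ynal
Product: 13 methyl (3S,4R,5Z)-4-hydroxy-6-methyl-3-{[(4S)-2,2,4-trimethyl-1,3-dioxolan-4-yl]acetyl}-8-(trimethylsilyl)oct-5-en-7-ynoate, via Z-enol borinate 11 (not isolated), via boron aldolate 12 (not isolated)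
Conditions: (−)-Ipc2BOTf (from (+)-α-pinene), iPr2NEt, CH2Cl2, −78 °C; then 4, −78 to −20 °C; then MeOH, pH 7 buffer, 30% H2O2, 0 °C
Reagents that add atoms: none
Why: Reagent-controlled boron aldol reaction: the bulky boron triflate enolises the less hindered C7 methylene (C9 is neopentylic) to the Z-enol borinate, whose chair-like transition state gives the 6,7-syn adduct, while the isopinocampheyl groups are expected to direct the enolate to the Si face of the aldehyde (6R); minor isomers are diastereomers of 13 (C10 is fixed) and separable, and 13 is taken on at once so that it does not lactonise before step 8.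

Step 8
Reactants: 13 methyl (3S,4R,5Z)-4-hydroxy-6-methyl-3-{[(4S)-2,2,4-trimethyl-1,3-dioxolan-4-yl]acetyl}-8-(trimethylsilyl)oct-5-en-7-ynoate
Product: 15 (4R,5R)-4-{(1R)-1-hydroxy-2-[(4S)-2,2,4-trimethyl-1,3-dioxolan-4-yl]ethyl}-5-[(1Z)-2-methyl-4-(trimethylsilyl)but-1-en-3-yn-1-yl]oxolan-2-one, via anti-diol ester 14 (not isolated)
Conditions: Me4NBH(OAc)3, MeCN/AcOH (1:1), −30 °C; then PPTS (cat.), PhH, 50 °C
Reagents that add atoms: none
Why: Evans–Saksena reduction: the C6 hydroxyl binds the acetoxyborohydride and delivers hydride to the C8 ketone through a chair-like six-membered transition state, giving the 1,3-anti diol (8R); acid-catalysed lactonisation under equilibrating conditions then selects the trans-disubstituted 6,12-lactone over the cis-disubstituted 8,12-isomer and leaves the C8 hydroxyl free.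

Step 9
Reactants: 15 (4R,5R)-4-{(1R)-1-hydroxy-2-[(4S)-2,2,4-trimethyl-1,3-dioxolan-4-yl]ethyl}-5-[(1Z)-2-methyl-4-(trimethylsilyl)but-1-en-3-yn-1-yl]oxolan-2-one
Product: 19 (4R,5R)-4-{(1R)-1-hydroxy-2-[(4S)-2,2,4-trimethyl-1,3-dioxolan-4-yl]ethyl}-3-methylidene-5-[(1Z)-2-methyl-4-(trimethylsilyl)but-1-en-3-yn-1-yl]oxolan-2-one, via dilithium dianion 16 (not isolated), via Mannich base 17 (not isolated), via ammonium iodide 18 (not isolated)
Conditions: LiN(iPr)2 (2.2 equiv), THF, −78 °C; CH2=NMe2+ I− (Eschenmoser's salt), −78 °C to rt; then MeI, THF, rt; then NaHCO3 (aq), CH2Cl2, rt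
Reagents that add atoms: N,N-dimethylmethyleneiminium iodide (Eschenmoser's salt), C=[N+](C)C.[I-]
Why: Standard α-methylenation of a γ-lactone (Mannich reaction of the lactone enolate, N-quaternisation, E1cB elimination) introduces C13 without touching C6 or C7; the C8 hydroxyl is simply carried as its alkoxide.

Step 10
Reactants: 19 (4R,5R)-4-{(1R)-1-hydroxy-2-[(4S)-2,2,4-trimethyl-1,3-dioxolan-4-yl]ethyl}-3-methylidene-5-[(1Z)-2-methyl-4-(trimethylsilyl)but-1-en-3-yn-1-yl]oxolan-2-one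
Product: 20 (1R)-1-{(2R,3R)-4-methylidene-2-[(1Z)-2-methyl-4-(trimethylsilyl)but-1-en-3-yn-1-yl]-5-oxooxolan-3-yl}-2-[(4S)-2,2,4-trimethyl-1,3-dioxolan-4-yl]ethyl 3-methylbutanoate
Conditions: 3-methylbutanoic anhydride, DMAP (cat.), Et3N, CH2Cl2, 0 °C to rt
Reagents that add atoms: 3-methylbutanoic anhydride, CC(C)CC(=O)OC(=O)CC(C)C
Why: DMAP-catalysed acylation of the only free hydroxyl (C8) proceeds with retention because the C8–O bond is not broken.

Step 11
Reactants: 20 (1R)-1-{(2R,3R)-4-methylidene-2-[(1Z)-2-methyl-4-(trimethylsilyl)but-1-en-3-yn-1-yl]-5-oxooxolan-3-yl}-2-[(4S)-2,2,4-trimethyl-1,3-dioxolan-4-yl]ethyl 3-methylbutanoate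
Product: 21 (1R,3S)-3,4-dihydroxy-3-methyl-1-{(2R,3R)-4-methylidene-2-[(1Z)-2-methyl-4-(trimethylsilyl)but-1-en-3-yn-1-yl]-5-oxooxolan-3-yl}butyl 3-methylbutanoate
Conditions: AcOH/H2O/THF (3:1:1), 40 °C
Reagents that add atoms: none
Why: Mild aqueous acid hydrolyses the acetonide, while the ester, the lactone and the silylalkyne are stable under these conditions.

Step 12
Reactants: 21 (1R,3S)-3,4-dihydroxy-3-methyl-1-{(2R,3R)-4-methylidene-2-[(1Z)-2-methyl-4-(trimethylsilyl)but-1-en-3-yn-1-yl]-5-oxooxolan-3-yl}butyl 3-methylbutanoate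
Product: 22 (1R,3S)-3,4-dihydroxy-1-{(2R,3R)-2-[(1Z)-4-iodo-2-methylbut-1-en-3-yn-1-yl]-4-methylidene-5-oxooxolan-3-yl}-3-methylbutyl 3-methylbutanoate
Conditions: N-iodosuccinimide, AgNO3 (10 mol%), acetone, rt, dark
Reagents that add atoms: N-iodosuccinimide, O=C1CCC(=O)N1I
Why: Silver-catalysed iododesilylation converts a trimethylsilylalkyne directly into the 1-iodoalkyne via a silver acetylide and is selective for the C–Si bond over the alkenes and hydroxyls.

Step 13
Reactants: 22 (1R,3S)-3,4-dihydroxy-1-{(2R,3R)-2-[(1Z)-4-iodo-2-methylbut-1-en-3-yn-1-yl]-4-methylidene-5-oxooxolan-3-yl}-3-methylbutyl 3-methylbutanoate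
Product: 23 (1R,3S)-3-hydroxy-1-{(2R,3R)-2-[(1Z)-4-iodo-2-methylbut-1-en-3-yn-1-yl]-4-methylidene-5-oxooxolan-3-yl}-3-methyl-4-oxobutyl 3-methylbutanoate
Conditions: SO3·pyridine, DMSO, iPr2NEt, CH2Cl2, 0 °C
Reagents that add atoms: none
Why: Parikh–Doering oxidation takes the primary alcohol of the 1,2-diol to the aldehyde without glycol cleavage, the tertiary hydroxyl being inert; the non-enolisable α-hydroxy aldehyde is used directly.

Step 14
Reactants: 23 (1R,3S)-3-hydroxy-1-{(2R,3R)-2-[(1Z)-4-iodo-2-methylbut-1-en-3-yn-1-yl]-4-methylidene-5-oxooxolan-3-yl}-3-methyl-4-oxobutyl 3-methylbutanoate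
Product: 24 (4Z,6R,7R,8R,10S)-1,10-dihydroxy-8-(3-methylbutanoyloxy)germacra-4,11(13)-dien-2-yn-12,6-olide (both C1 epimers)
Conditions: CrCl2 (6 equiv), NiCl2 (5 mol%), THF (0.002 M, slow addition of 23), rt
Reagents that add atoms: none
Why: Intramolecular Nozaki–Hiyama–Kishi reaction: divalent chromium converts the iodoalkyne into an alkynylchromium species that adds chemoselectively to the aldehyde (esters, lactone and free hydroxyl are tolerated), the established way to close ten-membered enyne rings from ω-iodoalkynyl aldehydes; the Z-enyne and the trans-lactone pre-bend the chain, and the C1 configuration is irrelevant because C1 is oxidised next.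

Step 15
Reactants: 24 (4Z,6R,7R,8R,10S)-1,10-dihydroxy-8-(3-methylbutanoyloxy)germacra-4,11(13)-dien-2-yn-12,6-olide (both C1 epimers)
Product: 25 (4Z,6R,7R,8R,10S)-10-hydroxy-8-(3-methylbutanoyloxy)-1-oxogermacra-4,11(13)-dien-2-yn-12,6-olide
Conditions: IBX, DMSO/THF, rt
Reagents that add atoms: none
Why: IBX oxidises the secondary propargylic alcohol of a 1,2-diol to the ketol without C–C cleavage, giving the α'-hydroxy ynone with the tertiary C10 hydroxyl intact.

Step 16
Reactants: 25 (4Z,6R,7R,8R,10S)-10-hydroxy-8-(3-methylbutanoyloxy)-1-oxogermacra-4,11(13)-dien-2-yn-12,6-olide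
Product: 26 (2Z,4Z,6R,7R,8R,10S)-3,10-epoxy-8-(3-methylbutanoyloxy)-1-oxogermacra-2,4,11(13)-trien-12,6-olide (target CNP0409052.1)
Conditions: (4-CF3C6H4)3PAuCl (5 mol%), AgOTf (5 mol%), toluene, rt
Reagents that add atoms: none
Why: The cationic monovalent gold complex binds the C2≡C3 triple bond of the ynone, the C10 hydroxyl attacks C3 anti to gold, and protodeauration of the C2–Au bond gives the 3(2H)-furanone. The closest known reaction is the gold-catalysed cycloisomerisation of acyclic α'-hydroxy ynones (2-hydroxyalk-4-yn-3-ones) to 3(2H)-furanones. The furanone ring (O, C3, C2, C1, C10) closes in the 5-endo-dig mode, which at the same time lays the oxygen bridge across the ten-membered carbocycle. No stereocentre is formed: C10 keeps its configuration because its C–O bond is not broken, and the C2=C3 geometry (C1 cis to O, C4 trans to C1 in the large ring) is dictated by the five-membered ring. The step needs O-attack at C3 in preference to reaction at the enyne alkene, the α-methylene lactone or the ester; this is secured by the 1,4-relationship of the hydroxyl oxygen and C3, by the polarisation of the ynone (C3 is its β-carbon) and by the angle strain of the in-ring alkyne that is released on closure, while the neutral, amine-free conditions spare the α-methylene lactone.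

**Compound list**

1 | (Z)-3-methylpent-2-en-4-yn-1-ol | OC/C=C(/C)C#C | starting material
2 | trimethyl{[(2Z)-3-methyl-5-(trimethylsilyl)pent-2-en-4-yn-1-yl]oxy}silane | C[Si](C)(C)OC/C=C(/C)C#C[Si](C)(C)C | intermediate
3 | (Z)-3-methyl-5-(trimethylsilyl)pent-2-en-4-yn-1-ol | OC/C=C(/C)C#C[Si](C)(C)C | intermediate
4 | (Z)-3-methyl-5-(trimethylsilyl)pent-2-en-4-ynal | O=C/C=C(/C)C#C[Si](C)(C)C | intermediate
5 | (S)-citramalic acid, (2S)-2-hydroxy-2-methylbutanedioic acid | C[C@](O)(CC(=O)O)C(=O)O | starting material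
6 | (2S)-2-methylbutane-1,2,4-triol | C[C@](O)(CCO)CO | intermediate
7 | 2-[(4S)-2,2,4-trimethyl-1,3-dioxolan-4-yl]ethan-1-ol | C[C@]1(CCO)COC(C)(C)O1 | intermediate
8 | 2-[(4S)-2,2,4-trimethyl-1,3-dioxolan-4-yl]acetaldehyde | C[C@]1(CC=O)COC(C)(C)O1 | intermediate
9 | methyl acrylate | C=CC(=O)OC | starting material
10 | methyl 4-oxo-5-[(4S)-2,2,4-trimethyl-1,3-dioxolan-4-yl]pentanoate | COC(=O)CCC(=O)C[C@@]1(C)COC(C)(C)O1 | intermediate
11 | methyl (3Z)-4-{[bis((1R,2S,3R,5R)-isopinocampheyl)boranyl]oxy}-5-[(4S)-2,2,4-trimethyl-1,3-dioxolan-4-yl]pent-3-enoate | COC(=O)C/C=C(/C[C@@]1(C)COC(C)(C)O1)OB([C@H]1[C@H](C)[C@H]2C[C@@H](C1)C2(C)C)[C@H]1[C@H](C)[C@H]2C[C@@H](C1)C2(C)C | intermediate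
12 | O-bis(isopinocampheyl)boranyl derivative of 13 at the C4 hydroxyl (boron aldolate) | C[Si](C)(C)C#C/C(C)=C\[C@@H](OB([C@H]1[C@H](C)[C@H]2C[C@@H](C1)C2(C)C)[C@H]1[C@H](C)[C@H]2C[C@@H](C1)C2(C)C)[C@H](CC(=O)OC)C(=O)C[C@@]1(C)COC(C)(C)O1 | intermediate
13 | methyl (3S,4R,5Z)-4-hydroxy-6-methyl-3-{[(4S)-2,2,4-trimethyl-1,3-dioxolan-4-yl]acetyl}-8-(trimethylsilyl)oct-5-en-7-ynoate | C[Si](C)(C)C#C/C(C)=C\[C@@H](O)[C@H](CC(=O)OC)C(=O)C[C@@]1(C)COC(C)(C)O1 | intermediate
14 | methyl (3R,4R,5Z)-4-hydroxy-3-{(1R)-1-hydroxy-2-[(4S)-2,2,4-trimethyl-1,3-dioxolan-4-yl]ethyl}-6-methyl-8-(trimethylsilyl)oct-5-en-7-ynoate | C[Si](C)(C)C#C/C(C)=C\[C@@H](O)[C@H](CC(=O)OC)[C@H](O)C[C@@]1(C)COC(C)(C)O1 | intermediate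
15 | (4R,5R)-4-{(1R)-1-hydroxy-2-[(4S)-2,2,4-trimethyl-1,3-dioxolan-4-yl]ethyl}-5-[(1Z)-2-methyl-4-(trimethylsilyl)but-1-en-3-yn-1-yl]oxolan-2-one | C[Si](C)(C)C#C/C(C)=C\[C@H]1OC(=O)C[C@@H]1[C@H](O)C[C@@]2(C)COC(C)(C)O2 | intermediate
16 | dilithium salt of 15 (side-chain alkoxide and lactone enolate) | [Li+].[Li+].C[Si](C)(C)C#C/C(C)=C\[C@H]1OC([O-])=C[C@@H]1[C@H]([O-])C[C@@]2(C)COC(C)(C)O2 | intermediate
17 | 3-[(dimethylamino)methyl] derivative of 15 (C3 epimers) | C[Si](C)(C)C#C/C(C)=C\[C@H]1OC(=O)C(CN(C)C)[C@@H]1[C@H](O)C[C@@]2(C)COC(C)(C)O2 | intermediate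
18 | trimethylammonium iodide derived from 17 by N-methylation | C[Si](C)(C)C#C/C(C)=C\[C@H]1OC(=O)C(C[N+](C)(C)C)[C@@H]1[C@H](O)C[C@@]2(C)COC(C)(C)O2.[I-] | intermediate
19 | (4R,5R)-4-{(1R)-1-hydroxy-2-[(4S)-2,2,4-trimethyl-1,3-dioxolan-4-yl]ethyl}-3-methylidene-5-[(1Z)-2-methyl-4-(trimethylsilyl)but-1-en-3-yn-1-yl]oxolan-2-one | C=C1C(=O)O[C@H](/C=C(/C)C#C[Si](C)(C)C)[C@H]1[C@H](O)C[C@@]2(C)COC(C)(C)O2 | intermediate
20 | (1R)-1-{(2R,3R)-4-methylidene-2-[(1Z)-2-methyl-4-(trimethylsilyl)but-1-en-3-yn-1-yl]-5-oxooxolan-3-yl}-2-[(4S)-2,2,4-trimethyl-1,3-dioxolan-4-yl]ethyl 3-methylbutanoate | C=C1C(=O)O[C@H](/C=C(/C)C#C[Si](C)(C)C)[C@H]1[C@H](OC(=O)CC(C)C)C[C@@]2(C)COC(C)(C)O2 | intermediate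
21 | (1R,3S)-3,4-dihydroxy-3-methyl-1-{(2R,3R)-4-methylidene-2-[(1Z)-2-methyl-4-(trimethylsilyl)but-1-en-3-yn-1-yl]-5-oxooxolan-3-yl}butyl 3-methylbutanoate | C=C1C(=O)O[C@H](/C=C(/C)C#C[Si](C)(C)C)[C@H]1[C@H](OC(=O)CC(C)C)C[C@](C)(O)CO | intermediate
22 | (1R,3S)-3,4-dihydroxy-1-{(2R,3R)-2-[(1Z)-4-iodo-2-methylbut-1-en-3-yn-1-yl]-4-methylidene-5-oxooxolan-3-yl}-3-methylbutyl 3-methylbutanoate | C=C1C(=O)O[C@H](/C=C(/C)C#CI)[C@H]1[C@H](OC(=O)CC(C)C)C[C@](C)(O)CO | intermediate
23 | (1R,3S)-3-hydroxy-1-{(2R,3R)-2-[(1Z)-4-iodo-2-methylbut-1-en-3-yn-1-yl]-4-methylidene-5-oxooxolan-3-yl}-3-methyl-4-oxobutyl 3-methylbutanoate | C=C1C(=O)O[C@H](/C=C(/C)C#CI)[C@H]1[C@H](OC(=O)CC(C)C)C[C@](C)(O)C=O | intermediate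
24 | (4Z,6R,7R,8R,10S)-1,10-dihydroxy-8-(3-methylbutanoyloxy)germacra-4,11(13)-dien-2-yn-12,6-olide (both C1 epimers) | C=C1C(=O)O[C@@H]2/C=C(/C)C#CC(O)[C@@](C)(O)C[C@@H](OC(=O)CC(C)C)[C@@H]12 | intermediate
25 | (4Z,6R,7R,8R,10S)-10-hydroxy-8-(3-methylbutanoyloxy)-1-oxogermacra-4,11(13)-dien-2-yn-12,6-olide | C=C1C(=O)O[C@@H]2/C=C(/C)C#CC(=O)[C@@](C)(O)C[C@@H](OC(=O)CC(C)C)[C@@H]12 | intermediate
26 | (2Z,4Z,6R,7R,8R,10S)-3,10-epoxy-8-(3-methylbutanoyloxy)-1-oxogermacra-2,4,11(13)-trien-12,6-olide (CNP0409052.1) | C=C1C(=O)O[C@@H]2/C=C(/C)C3=CC(=O)[C@](C)(C[C@@H](OC(=O)CC(C)C)[C@@H]12)O3 | target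

**Step count and risks**

Total steps: 16. Longest linear sequence: 14 steps (from 5, steps 3 to 16).

Steps most likely to fail:

Step 14 (ten-membered ring closure). Intermolecular addition leading to oligomers, and protodehalogenation of the alkynylchromium species, may outrun the slow closure of the strained ring. Fallback: generate the nucleophile reversibly from a terminal alkyne instead of from the iodoalkyne. Setting out from 21, the silyl group is removed (Bu4NF, AcOH, THF, 0 °C) to give the terminal alkyne diol, (1R,3S)-3,4-dihydroxy-3-methyl-1-{(2R,3R)-4-methylidene-2-[(1Z)-2-methylbut-1-en-3-yn-1-yl]-5-oxooxolan-3-yl}butyl 3-methylbutanoate F1. Parikh–Doering oxidation (SO3·pyridine, DMSO, iPr2NEt) gives the alkynyl aldehyde, the 4-oxo analogue F2. Intramolecular zinc acetylide addition (Zn(OTf)2, Et3N, toluene, high dilution, 40 °C) then closes the ring and comes back to the route at 24.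

Step 7 (aldol). Facial selectivity may erode, enolisation may occur toward C9, or the adduct may lactonise before the directed reduction, which would remove the free C6 hydroxyl that step 8 needs. Fallback: decouple enolate formation from C–C bond formation and change the control element. Setting out from 10, TMSOTf and Et3N (CH2Cl2, 0 °C) give the (Z)-silyl enol ether, methyl (3Z)-4-(trimethylsilyloxy)-5-[(4S)-2,2,4-trimethyl-1,3-dioxolan-4-yl]pent-3-enoate F3, whose regio- and geometric purity can be secured before coupling. A Mukaiyama aldol reaction with 4, catalysed by the N-tosyltryptophan-derived B-butyl oxazaborolidinone (EtCN, −78 °C, catalyst antipode chosen for Si-face attack), should give the syn adduct as its silyl ether, the O-trimethylsilyl derivative of 13 F4, which cannot lactonise. The silyl ether is cleaved in the acetic acid medium of step 8, so the sequence comes back to the route at 13.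

Step 6 (Stetter reaction). Base-induced β-elimination of the acetonide oxygen from the enolisable β-alkoxy aldehyde, or acyloin self-condensation, may consume 8 before conjugate addition. Fallback: reverse the polarity (acyl electrophile plus homoenolate). Setting out from 7, oxidation (TEMPO, PhI(OAc)2, MeCN/H2O) gives the acid, 2-[(4S)-2,2,4-trimethyl-1,3-dioxolan-4-yl]acetic acid F5. Thioesterification (EtSH, DCC, DMAP, CH2Cl2) gives the thioester, S-ethyl 2-[(4S)-2,2,4-trimethyl-1,3-dioxolan-4-yl]ethanethioate F6. Fukuyama coupling with IZnCH2CH2CO2Me (from methyl 3-iodopropanoate and zinc dust; PdCl2(PPh3)2 cat., THF/toluene, rt) comes back to the route at 10.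

**Further compounds**

F1 | step 14 | (1R,3S)-3,4-dihydroxy-3-methyl-1-{(2R,3R)-4-methylidene-2-[(1Z)-2-methylbut-1-en-3-yn-1-yl]-5-oxooxolan-3-yl}butyl 3-methylbutanoate | C=C1C(=O)O[C@H](/C=C(/C)C#C)[C@H]1[C@H](OC(=O)CC(C)C)C[C@](C)(O)CO
F2 | step 14 | (1R,3S)-3-hydroxy-3-methyl-1-{(2R,3R)-4-methylidene-2-[(1Z)-2-methylbut-1-en-3-yn-1-yl]-5-oxooxolan-3-yl}-4-oxobutyl 3-methylbutanoate | C=C1C(=O)O[C@H](/C=C(/C)C#C)[C@H]1[C@H](OC(=O)CC(C)C)C[C@](C)(O)C=O
F3 | step 7 | methyl (3Z)-4-(trimethylsilyloxy)-5-[(4S)-2,2,4-trimethyl-1,3-dioxolan-4-yl]pent-3-enoate | COC(=O)C/C=C(/C[C@@]1(C)COC(C)(C)O1)O[Si](C)(C)C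
F4 | step 7 | methyl (3S,4R,5Z)-6-methyl-3-{[(4S)-2,2,4-trimethyl-1,3-dioxolan-4-yl]acetyl}-8-(trimethylsilyl)-4-(trimethylsilyloxy)oct-5-en-7-ynoate | C[Si](C)(C)C#C/C(C)=C\[C@@H](O[Si](C)(C)C)[C@H](CC(=O)OC)C(=O)C[C@@]1(C)COC(C)(C)O1
F5 | step 6 | 2-[(4S)-2,2,4-trimethyl-1,3-dioxolan-4-yl]acetic acid | C[C@]1(CC(=O)O)COC(C)(C)O1
F6 | step 6 | S-ethyl 2-[(4S)-2,2,4-trimethyl-1,3-dioxolan-4-yl]ethanethioate | CCSC(=O)C[C@@]1(C)COC(C)(C)O1
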